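(The earlier runs and the new flask were generated by integration on assumed constants, noise included.)

all flasks: starting complex 0.050 M
- amber: incoming ligand 1.1 equiv; the very flask that is asked about, followed so far
- flask: incoming ligand 1.10 equiv; time 6.0 h

amber run (percent of the starting complex charged)

| time / h | complex with one exchanged / % | starting complex / % |
|---|---|---|
| 0.250 | 27.4 | 36.7 |
| 0.500 | 23.2 | 35.4 |
| 0.833 | 19.6 | 35.6 |
| 1.33 | 19.1 | 35.0 |
| 2.00 | 18.8 | 34.9 |
| 4.00 | 19.0 | 35.8 |

(readings scatter by 0.5 percentage points)

- west: at 6.0 h take out 90% of the complex with one exchanged then present, then wait 3.0 h
- east: at 6.0 h add starting complex, 50.0% of the amount charged, then wait 3.0 h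
- north-east: change nothing and wait 3.0 h more
- north: at 6.0 h add incoming ligand, 50.0% of the amount charged, then wait 3.0 h

- complex with one exchanged taken out counts as made
- the numbers in the tables scatter by 0.5 percentage points (one standard deviation)
- additions bring no volume worth counting

- complex with one exchanged, in percent of the starting complex first charged, at 6.0 h
- the option that brings most further complex with one exchanged ("none" if no option brings more than 2 percentage points) (west / east / north-east / north / none)
- complex with one exchanged present, with what was taken out counted in, in percent of the starting complex first charged, after east
- complex with one exchanged present, with what was taken out counted in, in percent of the starting complex first charged, after north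

Taking out the complex with one exchanged, B, is the move to back, provided that what it has turned into can return. In this flask the starting complex reads 36.7% at the first reading and 35.8% at the last, flat within the scatter, yet B falls on to a floor read at 19.0%. The reckoning here reads that floor as a balance with an unseen partner P, where forward and back rates are equal and their quotient holds no time.

The west gain is then s times the pool left after 90% of B is removed, less the B left behind, where the pool is B + P and s = B/(B + P). From below, if the fall seen went into P, P is at least 8.4 percentage points, which gives 5.3 points. From above, P is at most what the balance misses, 45 points, which gives 12 points.

The bracket tightens by hand: B's excess over the floor reads half after 0.250 h, and the same step back to the start, with P taken as nil there, gives a reading of P = 17 points. So the balance share, the part of the pool standing as B once both rates are equal, reads s = 0.530, and west is reckoned to gain 8 points. "Now" is reckoned at the floor, and east with it, on the expectation that added starting complex stands as flat as the starting complex in these readings. North is expected to restart exchange, which makes and uses B together, and s gives no figure for that.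

The forecast gives 19.1%, west, 27.6% and 13.6%, with west “giving about 33 counted”, a gain of 14 points, outside the bracket.

The flask gives 18.6%, and west gains 8.4 points; east ends at 18.6% and north at 19.3%. At 6.00 h this flask holds the isomer of the product, the partner P, at 18.6% beside 18.6% of the complex with one exchanged.

    starting complex + incoming ligand → leaving ligand + complex with one exchanged (k = 0.0910 L mol⁻¹ s⁻¹)
    complex with one exchanged + incoming ligand → leaving ligand + complex with two exchanged (k = 0.100 L mol⁻¹ s⁻¹)
    complex with two exchanged + incoming ligand → leaving ligand + complex with three exchanged (k = 0.0410 L mol⁻¹ s⁻¹)
    2 incoming ligand → self-condensation product (k = 0.0120 L mol⁻¹ s⁻¹)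
    complex with one exchanged ⇌ isomer of the product (K = 1.00, k = 4.80 × 10⁻⁴ s⁻¹)
    crystals ⇌ leaving ligand, rate k6*(cs6 - [leaving ligand]) while solid is left; crystals form when [leaving ligand] > cs6 (solubility = 39.0 mM, k = 0.0220 s⁻¹)

In the neighbour flask with 1.90 equiv of incoming ligand, the complex with one exchanged and the isomer of the product hold 31.3% together, so s gives 16.6% of the complex with one exchanged, and that flask holds 15.7%.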